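**Retrosynthetic overview**
- The pyrrole ring is closed last: the N–C2 bond of 2,3,4,7-tetrabromoindole is formed from an ortho-azido-β,β-dibromostyrene by a nitrenoid cyclisation in which one bromine shifts from C2 to C3 (new step).
- The gem-dibromovinyl group comes from dibromo-olefination of 2-azido-3,6-dibromobenzaldehyde.
- The azide comes from SNAr displacement of fluoride in 3,6-dibromo-2-fluorobenzaldehyde.
- The aldehyde comes from directed ortho-lithiation and formylation of commercial 1,4-dibromo-2-fluorobenzene.
- Ring order: the benzene ring is bought with both aryl bromides (future C4 and C7) in place; the five-membered ring is formed in the final step, which also places Br at C2 and C3.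

Assumption: the target is planar and achiral (no stereocentre), so no enantiocontrol is needed; the only stereocentres in the route are transient and racemic (in 3 and 7).

**Step 1**
Reactants: 1 1,4-dibromo-2-fluorobenzene
Product: 4 3,6-dibromo-2-fluorobenzaldehyde, via 3,6-dibromo-2-fluorophenyllithium 2 (not isolated), via lithium hemiaminolate 3 (not isolated)
Conditions: LiN(iPr)2 (LDA, commercial solution, 1.1 equiv), THF, −78 °C, 45 min; DMF (1.5 equiv), −78 °C, 30 min; 1 M aq. HCl, −78 °C to rt
Reagents that add atoms: N,N-dimethylformamide, CN(C)C=O
Why: Directed ortho-metalation, in which the C–H flanked by F and Br is the most acidic site, LDA at −78 °C deprotonates it without Br/Li exchange or aryne formation, and the aryllithium adds to DMF to give a hemiaminolate that releases the aldehyde on acid quench.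

**Step 2**
Reactants: 4 3,6-dibromo-2-fluorobenzaldehyde
Product: 5 2-azido-3,6-dibromobenzaldehyde
Conditions: NaN3 (1.3 equiv), DMSO, rt to 40 °C, 6 h, dark
Reagents that add atoms: sodium azide, [Na+].[N-]=[N+]=[N-]
Why: SNAr (addition–elimination), in which the ortho formyl group stabilises the Meisenheimer adduct and fluoride is displaced far faster than either ring bromide, while the low temperature avoids anthranil formation from the ortho-azido aldehyde.

**Step 3**
Reactants: 5 2-azido-3,6-dibromobenzaldehyde
Product: 6 2-azido-1,4-dibromo-3-(2,2-dibromovinyl)benzene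
Conditions: PPh3 (2.0 equiv), CBr4 (2.0 equiv), Zn dust (2.0 equiv), CH2Cl2, rt, 24 h (ylide pre-formed); then 5, 0 °C to rt, 2 h, dark
Reagents that add atoms: carbon tetrabromide, BrC(Br)(Br)Br (its CBr2 unit, delivered as Ph3P=CBr2)
Why: Ramirez (Corey–Fuchs) dibromo-olefination, in which the ylide is fully pre-formed with Zn so that no free PPh3 remains to attack the azide in a Staudinger reaction, and the Wittig reaction with the aryl aldehyde is fast at 0 °C; the geminal dibromide has no alkene geometry to control.

**Step 4**
Reactants: 6 2-azido-1,4-dibromo-3-(2,2-dibromovinyl)benzene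
Product: 8 2,3,4,7-tetrabromo-1H-indole, via 2,3,4,7-tetrabromo-3H-indole 7 (not isolated)
Conditions: Rh2(esp)2 (esp = α,α,α′,α′-tetramethyl-1,3-benzenedipropanoate; 5 mol %), 4 Å MS, toluene (0.05 M), 75 °C, 12 h, dark
Reagents that add atoms: none
Why: Proposed new method: a divalent-rhodium nitrenoid cyclisation with 1,2-bromine shift, in which Rh2(esp)2 extrudes N2 from the aryl azide to give a rhodium nitrenoid that closes onto the adjacent dibromovinyl group (4π-electron, five-atom electrocyclisation), forming the N–C2 bond and a benzylic cation at C3 next to the CBr2 centre; one bromine then migrates from C2 to C3 through a bridged bromiranium ion (no other group can migrate, and the resulting C2 cation is stabilised by nitrogen as the 2-bromo-3H-indole 7), and 3H-to-1H tautomerisation of 7 aromatises the ring, removes the racemic C3 centre and gives 8 with Br at C2 and C3, the aryl C–Br bonds being safe because no low-valent metal is present; closest known reaction type: the rhodium-carboxylate-catalysed conversion of β,β-disubstituted styryl azides into 2,3-disubstituted indoles with 1,2-shift of alkyl, aryl, acyl, sulfonyl or nitro groups, together with 1,2-halogen shifts through haliranium ions in cationic cycloisomerisations; to my knowledge a halogen has not been used as the migrating group, nor a gem-dihaloalkene as the acceptor, in this azide cascade.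

**Compound list**
1 | 1,4-dibromo-2-fluorobenzene | Fc1cc(Br)ccc1Br | starting material
2 | (3,6-dibromo-2-fluorophenyl)lithium (not isolated) | [Li]c1c(F)c(Br)ccc1Br | intermediate
3 | lithium (3,6-dibromo-2-fluorophenyl)(dimethylamino)methanolate (racemic, not isolated) | [Li]OC(N(C)C)c1c(F)c(Br)ccc1Br | intermediate
4 | 3,6-dibromo-2-fluorobenzaldehyde | O=Cc1c(F)c(Br)ccc1Br | intermediate
5 | 2-azido-3,6-dibromobenzaldehyde | O=Cc1c(N=[N+]=[N-])c(Br)ccc1Br | intermediate
6 | 2-azido-1,4-dibromo-3-(2,2-dibromovinyl)benzene | BrC(Br)=Cc1c(N=[N+]=[N-])c(Br)ccc1Br | intermediate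
7 | 2,3,4,7-tetrabromo-3H-indole (racemic at C3, not isolated) | BrC1=Nc2c(Br)ccc(Br)c2C1Br | intermediate
8 | 2,3,4,7-tetrabromo-1H-indole | Brc1[nH]c2c(Br)ccc(Br)c2c1Br | target

**Total step count:** 4
**Longest linear sequence:** 4 steps (1 → 4 → 5 → 6 → 8)

**Steps most likely to fail, with fallbacks**

Step 4 (the proposed new step). The di-ortho-substituted azide may bind the rhodium catalyst slowly, the electron-poor dibromoalkene may cyclise sluggishly, or the bromine shift may lose out to decomposition. The fallback uses known chemistry, sets out from 6 and comes back at 8. The azide of 6 is reduced chemoselectively (SnCl2·2H2O, EtOH, rt; the gem-dibromoalkene survives) to 3,6-dibromo-2-(2,2-dibromovinyl)aniline F1. The ring is then closed by the established zerovalent-palladium-catalysed intramolecular C–N coupling of ortho-(gem-dibromovinyl)anilines (Pd2(dba)3, P(tBu)3, K3PO4, toluene, 100 °C; the bulky phosphine makes insertion into the aryl C–Br bonds reversible, so the vinyl C–Br bond is the one that couples) to give 2,4,7-tribromo-1H-indole F2. Electrophilic bromination of the nucleophilic C3 position with NBS (1.0 equiv, DMF, 0 °C) then gives 8.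

Step 3. Residual phosphine or the ylide itself may attack the aryl azide, and the aldehyde is flanked by two ortho substituents. The fallback avoids phosphorus altogether, sets out from 5 and comes back at 6. Compound 5 is condensed with hydrazine hydrate (EtOH, rt) to (E)-(2-azido-3,6-dibromobenzylidene)hydrazine F3. This N-unsubstituted hydrazone is converted directly into the gem-dibromoalkene 6 by the copper-catalysed olefination of hydrazones with CBr4 (CuCl 10 mol %, aq. NH3, DMSO, rt), with loss of dinitrogen.

Step 2. Azide may displace fluoride slowly at this hindered position, may attack the formyl-activated C6–Br, or the product may cyclise to the anthranil. The fallback introduces nitrogen as an amine and makes the azide by diazotisation; it sets out from 4 and comes back at 5. Compound 4 is heated with 2,4-dimethoxybenzylamine (3 equiv) and K2CO3 in DMSO at 80 °C; imine formation plus fluoride displacement by the amine give the bis-adduct (E)-N-(2,4-dimethoxybenzyl)-1-{3,6-dibromo-2-[(2,4-dimethoxybenzyl)amino]phenyl}methanimine F4. TFA/H2O with 1,3-dimethoxybenzene as cation scavenger (rt) hydrolyses the imine and removes the N-benzyl group to give 2-amino-3,6-dibromobenzaldehyde F5, which is hindered and weakly nucleophilic and so resists self-condensation. Diazotisation and azide transfer (t-BuONO, Me3SiN3, MeCN, 0 °C to rt) then give 5.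

**Further compounds**
F1 | step 4 | 3,6-dibromo-2-(2,2-dibromovinyl)aniline | Nc1c(Br)ccc(Br)c1C=C(Br)Br
F2 | step 4 | 2,4,7-tribromo-1H-indole | Brc1cc2c(Br)ccc(Br)c2[nH]1
F3 | step 3 | (E)-(2-azido-3,6-dibromobenzylidene)hydrazine | N/N=C/c1c(N=[N+]=[N-])c(Br)ccc1Br
F4 | step 2 | (E)-N-(2,4-dimethoxybenzyl)-1-{3,6-dibromo-2-[(2,4-dimethoxybenzyl)amino]phenyl}methanimine | COc1ccc(C/N=C/c2c(Br)ccc(Br)c2NCc2ccc(OC)cc2OC)c(OC)c1
F5 | step 2 | 2-amino-3,6-dibromobenzaldehyde | Nc1c(Br)ccc(Br)c1C=O
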